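Product comes late in these runs, so first ask which given number a forecast for the new flask really hangs on.

| setting | theta | zeta | flask |
|---|---|---|---|
| substrate | 0.050 M | 0.075 M | 0.10 M |
| solid reagent | 0.15 M | 0.15 M | 0.150 M |
| catalyst | 1 mM | 1 mM | 1.0 mM |
| remark | run made earlier | run made earlier |  |

| run | time / min | product / % | substrate / % |
|---|---|---|---|
| theta | 6.00 | 1.6 | 99.3 |
| theta | 12.0 | 3.9 | 97.1 |
| theta | 20.0 | 8.2 | 92.3 |
| theta | 25.0 | 10.1 | 89.7 |
| theta | 30.0 | 13.8 | 88.3 |
| theta | 40.0 | 19.6 | 82.4 |
| zeta | 6.00 | 1.5 | 97.3 |
| zeta | 12.0 | 2.8 | 98.6 |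
| zeta | 20.0 | 4.7 | 95.1 |
| zeta | 25.0 | 6.2 | 92.1 |
| zeta | 30.0 | 8.4 | 90.0 |
| zeta | 40.0 | 12.4 | 87.8 |

(each reading ± 1 percentage point)

- given per volume of solution although it is solid: solid reagent
- at the start none of the solid reagent is in solution
- no earlier run changes the charge of catalyst; that part of a forecast is a guess

- factor on the rate of making product when 5.0% of the substrate are converted if catalyst is charged twice over
- factor on the rate when 5.0% of the substrate are converted if catalyst is charged at 0.20 mM instead

Take the substrate first: between 20.0 min and 40.0 min the theta run, at 0.050 M, makes product at 0.285 mM min⁻¹ and the zeta run, at 0.075 M, at 0.289 mM min⁻¹, so you may carry that rate to the new flask, and its charge of substrate matters for the amount needed, not for the pace. The scatter moves the theta rate by about 0.0354 mM min⁻¹, which you can live with. The solid reagent has the same charge in every flask, so it brings no error. The catalyst is different, because no run changes it, and neither factor can be read.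

What you can reckon is the delay, the clock time at which the straight line of the theta run cuts zero product: 5.61 min. The new flask needs 5.00 mM of product for its mark of 5.0%, so by my reckoning it arrives at 23.2 min, about 4.14 delays out. This gives a time and no factor.

The forecast, “Assuming a mixed regime, with comparable resistances”, says 1.4 (from 1 to 2) and 0.35 (from 0.2 to 0.85).

The flask gives 1.12 and 0.662.

    solid reagent ⇌ partner, rate k1*(cs1 - [partner]) while solid is left; crystals form when [partner] > cs1 (solubility = 0.0620 M, k = 0.00940 min⁻¹)
    substrate + partner + catalyst → product + catalyst, rate k2*[substrate]*[partner]*[catalyst]/(1 + ([substrate]/sat2)) (37.0 mM, k = 3800 M⁻² min⁻¹)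
    2 catalyst ⇌ resting dimer (K = 3200 M⁻¹, k = 41.0 M⁻¹ min⁻¹)

The flask reaches its mark at 22.5 min, against the 23.2 min reckoned from the delay. At 23.8 min the flask makes partner 1.66 times faster than it uses it up, each step taken net, and at 50.0 min still 1.27 times, while partner goes from 0.00772 M at 25.0 min to 0.0113 M at 50.0 min. In the flask with twice the catalyst the mark comes at 19.0 min; if you hold the delay at 5.61 min, that leaves 13.4 min for the 5.00 mM, against 16.8 min in the first flask, a mean pace 1.25 times the first flask's and so more than the factor of 1.12 on the rate at the mark.

(The earlier runs and the new flask were computed on assumed constants, noise included.)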